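**Plan**
- Retrosynthesis: the ester C–O bond at C3 is cut first, then the C3–O bond of ring A back to a C3–H bond, then the central C15=C15' double bond, which halves the C40 polyene into two C20 aldehydes.
- Forward: all-trans-retinal 1 is coupled reductively to β-carotene 2, 2 is hydroxylated at C3 of one ring to (3R)-β-cryptoxanthin 3, and 3 is acylated with oleoyl chloride 4 to the target 5. Both six-membered rings come ready-made in 1; no ring is formed.
- Enabling feature: the two end rings of 2 are identical 2,6,6-trimethylcyclohexene rings. In each, C3 is an unactivated ring methylene between C2 and the allylic C4, so a hydroxylase that reaches C3 of either ring gives the same alcohol, whereas a small chemical oxidant would attack C4.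
- Stereochemistry: the only stereocentre (C3, R) is set by the enzyme in the C–H hydroxylation and is not touched afterwards. The all-E polyene comes from 1 and an E-selective coupling; the 9Z alkene comes with 4.

Key step: step 2

Assumption: the hydroxylase of step 2 is taken to be obtainable as a recombinant membrane preparation with its electron-transfer partners; all polyenes are handled under argon in dim light.

**Step 1**
Reactants: 1 all-trans-retinal (two molecules)
Product: 2 all-E-β-carotene
Conditions: TiCl3, LiAlH4, THF, 0 °C then reflux; 1 in THF added, reflux, Ar, dark; filtration through Florisil, recrystallisation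
Reagents that add atoms: none
Why: McMurry reductive carbonyl coupling, in which low-valent titanium joins the two aldehyde carbons (C15 and C15') and removes both oxygens, is established for this polyenal; the new central double bond should form mainly E, the all-E isomer is enriched by crystallisation, and no stereocentre arises.

**Step 2**
Reactants: 2 all-E-β-carotene
Product: 3 (3R)-β-cryptoxanthin
Conditions: recombinant β-carotene 3-hydroxylase (CrtZ-family non-heme diiron monooxygenase, N-terminally truncated plant-type variant, E. coli membrane fraction), ferredoxin, ferredoxin–NADP+ reductase, NADP+ (cat.), D-glucose, glucose dehydrogenase, FeSO4 (cat.), catalase, air, 2 added as a Tween 80/phosphatidylcholine dispersion, Tris-HCl buffer pH 7.5, 30 °C, dark; stopped at partial conversion; SiO2 chromatography, recovered 2 recycled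
Reagents that add atoms: dioxygen (from air), O=O
Why: The diiron centre, reduced to two divalent iron ions by NADPH through ferredoxin, binds O2 and forms a high-valent iron-oxo species that abstracts the pro-R hydrogen atom from C3 of one ring, and rebound of the iron-bound hydroxyl onto the C3 radical from the same face makes the C3–O bond with retention, the second oxygen atom leaving as water. The closest known reaction type is the enzymatic 3-hydroxylation of carotenoid β-rings by membrane-bound diiron monooxygenases, a C–H hydroxylation of the kind carried out by the fatty-acid hydroxylase family; no ring is closed. The new stereocentre C3 is controlled by the enzyme alone, since 2 is achiral: only one of the two enantiotopic hydrogens on C3 can reach the oxo group, which gives the 3R alcohol. Site selectivity for the homoallylic C3 over the weaker allylic C4–H follows from binding and not from bond strength, because the rigid all-E polyene rod of 2 lies in a hydrophobic channel and fixes the depth of the ring so that C3, the ring carbon farthest from the chain, points at the metal. Because the two end rings of 2 are related by symmetry, the first hydroxylation can give only one compound. Hydroxylation of the second ring is the competing reaction and is held back by a truncated enzyme variant that releases the monoalcohol, by stopping at partial conversion and by the easy chromatographic separation of hydrocarbon, monoalcohol and diol.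

**Step 3**
Reactants: 3 (3R)-β-cryptoxanthin; 4 oleoyl chloride
Product: 5 (3R)-β-cryptoxanthin oleate
Conditions: 4 (1.5 equiv), pyridine, DMAP (cat.), CH2Cl2, 0 °C to rt, Ar, dark; SiO2 chromatography
Reagents that add atoms: none
Why: Esterification of a secondary alcohol by nucleophilic acyl substitution on an acyl chloride with pyridine as base should proceed without touching the C3–O bond, so the 3R configuration is retained, and the mild, dark, oxygen-free conditions should leave the all-E polyene and the Z alkene of the acyl chain unchanged.

**Compound list**
1 | all-trans-retinal | CC1=C(/C=C/C(C)=C/C=C/C(C)=C/C=O)C(C)(C)CCC1 | starting material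
2 | all-E-β-carotene (β,β-carotene) | CC1=C(/C=C/C(C)=C/C=C/C(C)=C/C=C/C=C(C)/C=C/C=C(C)/C=C/C2=C(C)CCCC2(C)C)C(C)(C)CCC1 | intermediate
3 | (3R)-β-cryptoxanthin ((3R)-β,β-caroten-3-ol, all-E) | O[C@@H]1CC(C)=C(/C=C/C(C)=C/C=C/C(C)=C/C=C/C=C(C)/C=C/C=C(C)/C=C/C2=C(C)CCCC2(C)C)C(C)(C)C1 | intermediate
4 | oleoyl chloride ((9Z)-octadec-9-enoyl chloride) | CCCCCCCC/C=C\CCCCCCCC(=O)Cl | starting material
5 | (3R)-β-cryptoxanthin oleate ((3R)-β,β-caroten-3-yl (9Z)-octadec-9-enoate, all-E polyene) | CCCCCCCC/C=C\CCCCCCCC(=O)O[C@@H]1CC(C)=C(/C=C/C(C)=C/C=C/C(C)=C/C=C/C=C(C)/C=C/C=C(C)/C=C/C2=C(C)CCCC2(C)C)C(C)(C)C1 | target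

Total step count: 3
Longest linear sequence: 3 steps (1 → 2 → 3 → 5)

**Steps most likely to fail**

Step 2 (highest risk). The monoalcohol may be hydroxylated further at the second ring, turnover may stall because the water-insoluble substrate reaches the membrane enzyme poorly, and the polyene may bleach oxidatively in aerated buffer. The fallback sets out from 1 and comes back at 3. It gives up C–H oxidation on the C40 skeleton and brings the C3 stereocentre in with a C15 building block, joined to a C25 aldehyde by a Wittig reaction at C11=C12. Wittig extension of 1 with (triphenylphosphoranylidene)acetaldehyde (toluene, 80 °C) should give β-apo-14'-carotenal F1. A second Wittig reaction with 2-(triphenylphosphoranylidene)propanal (toluene, reflux) should give β-apo-12'-carotenal F2. Separately, (3R)-3-hydroxy-β-ionone F3, a known compound taken from commercial supply, would be treated with excess vinylmagnesium bromide (THF, −20 °C to rt) to give (3R)-3-hydroxy-vinyl-β-ionol F4, the tertiary carbinol as both epimers, which is of no consequence. PPh3·HBr in MeOH at rt should convert F4, with allylic transposition, into [(3R)-3-hydroxy-β-ionylideneethyl]triphenylphosphonium bromide F5. Wittig olefination of F2 with F5 (NaOMe, MeOH/CH2Cl2, 0 °C to rt), then thermal equilibration to the all-E isomer in refluxing heptane, should deliver 3.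

Step 1. Coupling may stop at the pinacol stage, or the low-valent titanium and its Lewis-acidic chlorides may partly reduce or E/Z-scramble the polyene. The fallback sets out from 1 and comes back at 2, replacing the reductive coupling by a C20 + C20 Wittig olefination. Reduction of 1 with NaBH4 (EtOH, 0 °C) should give all-trans-retinol F6. PPh3·HBr in MeOH should convert F6 into retinyltriphenylphosphonium bromide F7. Reaction of F7 with a second portion of 1 (NaOMe, MeOH, 0 °C to rt), then thermal isomerisation in refluxing heptane and crystallisation, should give 2.

Step 3. Hydrogen chloride released from the acid chloride may cause E/Z isomerisation and acid-promoted degradation of the polyene, and acylation may be incomplete. The fallback sets out from 3 and comes back at 5 without using 4. It is a Steglich esterification with free oleic acid activated in the flask (N,N'-diisopropylcarbodiimide, DMAP cat., CH2Cl2, 0 °C to rt, Ar, dark), so that no chloride or strong acid is present at any point. No new isolated compound arises.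

**Further compounds**
F1 | step 2 | β-apo-14'-carotenal | CC1=C(/C=C/C(C)=C/C=C/C(C)=C/C=C/C=O)C(C)(C)CCC1
F2 | step 2 | β-apo-12'-carotenal | CC1=C(/C=C/C(C)=C/C=C/C(C)=C/C=C/C=C(C)/C=O)C(C)(C)CCC1
F3 | step 2 | (3R)-3-hydroxy-β-ionone | O[C@@H]1CC(C)=C(/C=C/C(C)=O)C(C)(C)C1
F4 | step 2 | (3R)-3-hydroxy-vinyl-β-ionol ((1E)-1-[(4R)-4-hydroxy-2,6,6-trimethylcyclohex-1-en-1-yl]-3-methylpenta-1,4-dien-3-ol, both carbinol epimers) | O[C@@H]1CC(C)=C(/C=C/C(C)(O)C=C)C(C)(C)C1
F5 | step 2 | [(3R)-3-hydroxy-β-ionylideneethyl]triphenylphosphonium bromide ([(2E,4E)-5-[(4R)-4-hydroxy-2,6,6-trimethylcyclohex-1-en-1-yl]-3-methylpenta-2,4-dienyl]triphenylphosphonium bromide) | O[C@@H]1CC(C)=C(/C=C/C(C)=C/C[P+](c2ccccc2)(c2ccccc2)c2ccccc2)C(C)(C)C1.[Br-]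
F6 | step 1 | all-trans-retinol | CC1=C(/C=C/C(C)=C/C=C/C(C)=C/CO)C(C)(C)CCC1
F7 | step 1 | retinyltriphenylphosphonium bromide | CC1=C(/C=C/C(C)=C/C=C/C(C)=C/C[P+](c2ccccc2)(c2ccccc2)c2ccccc2)C(C)(C)CCC1.[Br-]
F0 | step 3 | none | none
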